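**Retrosynthetic overview**
- The last bond made is C3–C1′: a palladium-catalysed Heck-type C3–H alkenylation joins the unprotected bicyclic pyranodienone core and an (E)-alkenyl iodide side chain.
- The pyran ring is formed second, by 6-endo-dig oxa-Michael closure of a 3-ethynyl-4-(hydroxymethyl)cyclohexenone; the alkyne comes from conjugate alkynylation of an enone followed by Saegusa–Ito oxidation.
- The carbocycle is formed first, by organocatalytic Michael addition of a protected 3-hydroxypropanal to pent-1-en-3-one and aldol condensation; the C7/C8 cis-diol comes from dihydroxylation anti to the C8a substituent.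
- The side chain comes from Brown anti-crotylation of methacrolein, hydroxyl-directed epoxidation, sulfonium-ylide homologation, cross-metathesis with a vinylboronate and iododeboronation.

Assumption: atom labels (C1, C3, C4, C4a, C5–C8, C8a; primed numbers for the side chain) follow the isochromenone numbering of the target, whose SMILES reads (7S,8S,8aS) in the core and (1′E,3′S,4′R,5′R) in the side chain; the C3 aldehyde building block is bought as its silyl ether.

**Route**

Step 1
Reactants: 1 3-((tert-butyldimethylsilyl)oxy)propanal; 2 pent-1-en-3-one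
Product: 3 (S)-2-(((tert-butyldimethylsilyl)oxy)methyl)-5-oxoheptanal
Conditions: (S)-2-(methoxydiphenylmethyl)pyrrolidine (5 mol %), ethyl 3,4-dihydroxybenzoate (20 mol %), neat, 4 °C, 36 h
Reagents that add atoms: none
Why: Organocatalytic enamine Michael addition: the E-enamine of 1 adds to the vinyl ketone (activated by the catechol hydrogen-bond donor) on the face opposite the diarylmethyl group of the (S)-catalyst, which sets the future C8a stereocentre as (S)-3.

Step 2
Reactants: 3 (S)-2-(((tert-butyldimethylsilyl)oxy)methyl)-5-oxoheptanal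
Product: 4 (R)-4-(((tert-butyldimethylsilyl)oxy)methyl)-2-methylcyclohex-2-en-1-one
Conditions: LiOH (0.2 equiv), i-PrOH, rt (crude 3 used directly)
Reagents that add atoms: none
Why: Intramolecular aldol condensation: only the ethyl-ketone α-carbon can reach the aldehyde through a six-membered ring, dehydration gives the 2-methyl enone, and catalytic hydroxide at room temperature is mild enough to keep the γ-stereocentre and the β-silyloxy group.

Step 3
Reactants: 4 (R)-4-(((tert-butyldimethylsilyl)oxy)methyl)-2-methylcyclohex-2-en-1-one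
Product: 5 (2S,3S,4S)-4-(((tert-butyldimethylsilyl)oxy)methyl)-2,3-dihydroxy-2-methylcyclohexan-1-one
Conditions: OsO4 (5 mol %), NMO (1.5 equiv), acetone/H2O (5:1), rt
Reagents that add atoms: N-methylmorpholine N-oxide (C[N+]1([O-])CCOCC1); water (O)
Why: Upjohn syn-dihydroxylation: OsO4 adds to the C7=C8 enone bond on the face opposite the adjacent C8a substituent, giving the cis-7,8-diol trans to CH2OTBS, that is (7S,8S).

Step 4
Reactants: 5 (2S,3S,4S)-4-(((tert-butyldimethylsilyl)oxy)methyl)-2,3-dihydroxy-2-methylcyclohexan-1-one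
Product: 6 (2S,3S,4S)-4-(((tert-butyldimethylsilyl)oxy)methyl)-2-methyl-2,3-bis((triethylsilyl)oxy)cyclohexan-1-one
Conditions: Et3SiOTf (2.6 equiv), 2,6-lutidine (4 equiv), CH2Cl2, −78 to 0 °C
Reagents that add atoms: triethylsilyl trifluoromethanesulfonate (CC[Si](CC)(CC)OS(=O)(=O)C(F)(F)F)
Why: Silyl ether formation with the reactive silyl triflate, which silylates the tertiary α-keto hydroxyl as well as the secondary one and so masks both for the enolate and organozinc steps.

Step 5
Reactants: 6 (2S,3S,4S)-4-(((tert-butyldimethylsilyl)oxy)methyl)-2-methyl-2,3-bis((triethylsilyl)oxy)cyclohexan-1-one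
Product: 8 (4S,5S,6S)-4-(((tert-butyldimethylsilyl)oxy)methyl)-6-methyl-5,6-bis((triethylsilyl)oxy)cyclohex-2-en-1-one, via trimethylsilyl enol ether 7 (not isolated)
Conditions: LiN(SiMe3)2, Me3SiCl, THF, −78 °C; then Pd(OAc)2 (10 mol %), O2 (1 atm), DMSO, 40 °C
Reagents that add atoms: none
Why: Saegusa–Ito oxidation: the ketone can enolise only towards C5 because C7 is quaternary, and divalent palladium converts the silyl enol ether into the C4a=C5 enone by β-hydride elimination.

Step 6
Reactants: 8 (4S,5S,6S)-4-(((tert-butyldimethylsilyl)oxy)methyl)-6-methyl-5,6-bis((triethylsilyl)oxy)cyclohex-2-en-1-one; 9 ethynyltrimethylsilane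
Product: 12 (4S,5S,6S)-4-(((tert-butyldimethylsilyl)oxy)methyl)-6-methyl-5,6-bis((triethylsilyl)oxy)-3-((trimethylsilyl)ethynyl)cyclohex-2-en-1-one, via ((trimethylsilyl)ethynyl)zinc bromide 10 (not isolated), via β-alkynyl silyl enol ether 11 (not isolated)
Conditions: 9, n-BuLi, THF, −78 °C, then ZnBr2, 0 °C; 8, t-BuMe2SiOTf, Et2O/THF, −40 °C; then Pd(OAc)2 (15 mol %), O2 (1 atm), DMSO, 45 °C
Reagents that add atoms: none
Why: Silyl-triflate-promoted conjugate addition of an alkynylzinc reagent gives the β-alkynyl silyl enol ether, and a second Saegusa–Ito oxidation restores the enone, so the alkyne ends up on sp2 carbon C4a and the transient C4a stereocentre is erased.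

Step 7
Reactants: 12 (4S,5S,6S)-4-(((tert-butyldimethylsilyl)oxy)methyl)-6-methyl-5,6-bis((triethylsilyl)oxy)-3-((trimethylsilyl)ethynyl)cyclohex-2-en-1-one
Product: 14 (7S,8S,8aS)-7,8-dihydroxy-7-methyl-1,7,8,8a-tetrahydro-6H-isochromen-6-one, via ethynyl triol 13 (not isolated)
Conditions: Bu4NF (6 equiv), THF, 0 °C to rt; then K2CO3 (0.2 equiv), MeOH, 0 °C
Reagents that add atoms: none
Why: Fluoride removes all four silyl groups and the freed primary alkoxide closes the pyran ring by 6-endo-dig oxa-Michael (1,6-) addition to the δ-carbon C3 of the ethynyl enone; attack at C4 is electronically disfavoured and attack by the C8 hydroxyl would create a bridgehead alkene.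

Step 8
Reactants: 15 2-methylprop-2-enal; 16 (E)-but-2-ene
Product: 19 (3R,4R)-2,4-dimethylhexa-1,5-dien-3-ol, via (E)-but-2-en-1-ylpotassium 17 (not isolated), via (E)-crotyldiisopinocampheylborane 18 (not isolated)
Conditions: 16, n-BuLi, KOt-Bu, THF, −78 to −45 °C; (+)-Ipc2BOMe (from (−)-α-pinene), −78 °C; BF3·OEt2; 15, −78 °C; then NaOH, H2O2, 0 °C to rt
Reagents that add atoms: none
Why: Brown anti-crotylboration through a chair Zimmerman–Traxler transition state: the E-crotyl geometry gives the anti relationship and the (1S,2R,3S,5S)-isopinocampheyl groups give the (3R,4R) configuration, which becomes C4′(R) and C5′(R) of the target.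

Step 9
Reactants: 19 (3R,4R)-2,4-dimethylhexa-1,5-dien-3-ol
Product: 20 (1R,2R)-2-methyl-1-[(2S)-2-methyloxiran-2-yl]but-3-en-1-ol
Conditions: VO(acac)2 (2 mol %), t-BuOOH (1.5 equiv), CH2Cl2, 0 °C to rt
Reagents that add atoms: tert-butyl hydroperoxide (CC(C)(C)OO)
Why: Hydroxyl-directed vanadium-catalysed epoxidation: only the allylic (not the homoallylic) alkene reacts, and A(1,2) strain with the 2-methyl group in the vanadate-ester transition state gives the erythro epoxy alcohol, which fixes C3′ as S.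

Step 10
Reactants: 20 (1R,2R)-2-methyl-1-[(2S)-2-methyloxiran-2-yl]but-3-en-1-ol
Product: 21 (1R,2R)-2-methyl-1-[(2S)-2-methyloxiran-2-yl]butan-1-ol
Conditions: H2 (1 atm), RhCl(PPh3)3 (5 mol %), benzene, rt
Reagents that add atoms: none
Why: Homogeneous hydrogenation reduces the monosubstituted alkene to the ethyl group without hydrogenolysis of the epoxide and without touching a stereocentre.

Step 11
Reactants: 21 (1R,2R)-2-methyl-1-[(2S)-2-methyloxiran-2-yl]butan-1-ol
Product: 22 (3S,4R,5R)-3,5-dimethylhept-1-ene-3,4-diol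
Conditions: Me3S+ I− (4 equiv), n-BuLi (3.8 equiv), THF, −10 °C to rt
Reagents that add atoms: trimethylsulfonium iodide (C[S+](C)C.[I-])
Why: One-carbon homologation of a terminal epoxide with excess dimethylsulfonium methylide (ylide opening at the CH2 terminus, then ylide-mediated elimination of dimethyl sulfide) gives the tertiary allylic alcohol with C3′ untouched; any Payne isomer drains back through the terminal epoxide, the only one the ylide opens.

Step 12
Reactants: 22 (3S,4R,5R)-3,5-dimethylhept-1-ene-3,4-diol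
Product: 23 (1E,3S,4R,5R)-3,5-dimethyl-1-(4,4,5,5-tetramethyl-1,3,2-dioxaborolan-2-yl)hept-1-ene-3,4-diol
Conditions: 4,4,5,5-tetramethyl-2-vinyl-1,3,2-dioxaborolane (3 equiv), [1,3-bis(2,4,6-trimethylphenyl)imidazolidin-2-ylidene]dichloro(2-isopropoxybenzylidene)ruthenium (second-generation Hoveyda–Grubbs catalyst, 5 mol %), CH2Cl2, 40 °C
Reagents that add atoms: 4,4,5,5-tetramethyl-2-vinyl-1,3,2-dioxaborolane (C=CB1OC(C)(C)C(C)(C)O1)
Why: Olefin cross-metathesis of the allylic alcohol with excess vinylboronate releases ethene and gives the E-alkenylboronate under thermodynamic control.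

Step 13
Reactants: 23 (1E,3S,4R,5R)-3,5-dimethyl-1-(4,4,5,5-tetramethyl-1,3,2-dioxaborolan-2-yl)hept-1-ene-3,4-diol
Product: 24 (1E,3S,4R,5R)-1-iodo-3,5-dimethylhept-1-ene-3,4-diol
Conditions: NaOH (3 M aq), then I2 (1.5 equiv), THF, 0 °C to rt
Reagents that add atoms: iodine (II)
Why: Iododeboronation of the preformed boronate ate complex is an ipso substitution with retention, so the E-alkenyl iodide is obtained.

Step 14
Reactants: 14 (7S,8S,8aS)-7,8-dihydroxy-7-methyl-1,7,8,8a-tetrahydro-6H-isochromen-6-one; 24 (1E,3S,4R,5R)-1-iodo-3,5-dimethylhept-1-ene-3,4-diol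
Product: 25 (7S,8S,8aS)-3-[(1E,3S,4R,5R)-3,4-dihydroxy-3,5-dimethylhept-1-en-1-yl]-7,8-dihydroxy-7-methyl-1,7,8,8a-tetrahydro-6H-isochromen-6-one
Conditions: Pd(OAc)2 (10 mol %), P(2-furyl)3 (20 mol %), AgOAc (2 equiv), DMF, 50 °C, dark
Reagents that add atoms: none
Why: Proposed new method: a Heck-type C3–H alkenylation of a cyclic δ-alkoxy dienone by an alkenyl iodide, in which oxidative addition of 24 to zerovalent palladium and iodide abstraction by AgOAc give a cationic alkenylpalladium that inserts into the polarised C3=C4 enol-ether bond with carbon delivered to C3 (the oxygen-bearing, δ-electrophilic terminus), the resulting C4-palladium species is a palladium dienolate that can change face through its oxygen-bound form and then lose the C3 hydrogen by syn β-hydride elimination (acetate-assisted palladation of the C3–H bond followed by reductive elimination would give the same product), so the C3–C1′ bond forms with retention of the E geometry and without touching any stereocentre; the closest known reactions are the Heck-type C2 arylation of chromones, the Heck arylation of 3-alkoxyacrylates at the alkoxy-bearing carbon and the α-selective Heck coupling of cyclic enol ethers.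

**Compound list**
1 | 3-((tert-butyldimethylsilyl)oxy)propanal | O=CCCO[Si](C)(C)C(C)(C)C | starting material
2 | pent-1-en-3-one | C=CC(=O)CC | starting material
3 | (S)-2-(((tert-butyldimethylsilyl)oxy)methyl)-5-oxoheptanal | CCC(=O)CC[C@H](C=O)CO[Si](C)(C)C(C)(C)C | intermediate
4 | (R)-4-(((tert-butyldimethylsilyl)oxy)methyl)-2-methylcyclohex-2-en-1-one | C1CC(=O)C(C)=C[C@@H]1CO[Si](C)(C)C(C)(C)C | intermediate
5 | (2S,3S,4S)-4-(((tert-butyldimethylsilyl)oxy)methyl)-2,3-dihydroxy-2-methylcyclohexan-1-one | C1CC(=O)[C@@](C)(O)[C@@H](O)[C@@H]1CO[Si](C)(C)C(C)(C)C | intermediate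
6 | (2S,3S,4S)-4-(((tert-butyldimethylsilyl)oxy)methyl)-2-methyl-2,3-bis((triethylsilyl)oxy)cyclohexan-1-one | C1CC(=O)[C@@](C)(O[Si](CC)(CC)CC)[C@@H](O[Si](CC)(CC)CC)[C@@H]1CO[Si](C)(C)C(C)(C)C | intermediate
7 | trimethylsilyl enol ether of 6 (C5=C6 enol ether; C7, C8, C8a unchanged) | C1C=C(O[Si](C)(C)C)[C@@](C)(O[Si](CC)(CC)CC)[C@@H](O[Si](CC)(CC)CC)[C@@H]1CO[Si](C)(C)C(C)(C)C | intermediate
8 | (4S,5S,6S)-4-(((tert-butyldimethylsilyl)oxy)methyl)-6-methyl-5,6-bis((triethylsilyl)oxy)cyclohex-2-en-1-one | C1=CC(=O)[C@@](C)(O[Si](CC)(CC)CC)[C@@H](O[Si](CC)(CC)CC)[C@@H]1CO[Si](C)(C)C(C)(C)C | intermediate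
9 | ethynyltrimethylsilane | C#C[Si](C)(C)C | starting material
10 | ((trimethylsilyl)ethynyl)zinc bromide | C[Si](C)(C)C#C[Zn]Br | intermediate
11 | tert-butyldimethylsilyl enol ether (C5=C6) of the 4a-((trimethylsilyl)ethynyl) ketone, major isomer with the alkynyl group trans to CH2OTBS | [C@H]1(C#C[Si](C)(C)C)C=C(O[Si](C)(C)C(C)(C)C)[C@@](C)(O[Si](CC)(CC)CC)[C@@H](O[Si](CC)(CC)CC)[C@@H]1CO[Si](C)(C)C(C)(C)C | intermediate
12 | (4S,5S,6S)-4-(((tert-butyldimethylsilyl)oxy)methyl)-6-methyl-5,6-bis((triethylsilyl)oxy)-3-((trimethylsilyl)ethynyl)cyclohex-2-en-1-one | C1(C#C[Si](C)(C)C)=CC(=O)[C@@](C)(O[Si](CC)(CC)CC)[C@@H](O[Si](CC)(CC)CC)[C@@H]1CO[Si](C)(C)C(C)(C)C | intermediate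
13 | (4S,5S,6S)-3-ethynyl-5,6-dihydroxy-4-(hydroxymethyl)-6-methylcyclohex-2-en-1-one | C1(C#C)=CC(=O)[C@@](C)(O)[C@@H](O)[C@@H]1CO | intermediate
14 | (7S,8S,8aS)-7,8-dihydroxy-7-methyl-1,7,8,8a-tetrahydro-6H-isochromen-6-one | C1=CC2=CC(=O)[C@@](C)(O)[C@@H](O)[C@@H]2CO1 | intermediate
15 | 2-methylprop-2-enal (methacrolein) | CC(=C)C=O | starting material
16 | (E)-but-2-ene | C/C=C/C | starting material
17 | (E)-but-2-en-1-ylpotassium | C/C=C/[CH2-].[K+] | intermediate
18 | (E)-but-2-en-1-yl-bis[(1S,2R,3S,5S)-isopinocampheyl]borane | C/C=C/CB([C@H]1C[C@H]2C[C@@H]([C@@H]1C)C2(C)C)[C@H]1C[C@H]2C[C@@H]([C@@H]1C)C2(C)C | intermediate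
19 | (3R,4R)-2,4-dimethylhexa-1,5-dien-3-ol | C=C[C@@H](C)[C@@H](O)C(C)=C | intermediate
20 | (1R,2R)-2-methyl-1-[(2S)-2-methyloxiran-2-yl]but-3-en-1-ol | C=C[C@@H](C)[C@@H](O)[C@@]1(C)OC1 | intermediate
21 | (1R,2R)-2-methyl-1-[(2S)-2-methyloxiran-2-yl]butan-1-ol | CC[C@@H](C)[C@@H](O)[C@@]1(C)OC1 | intermediate
22 | (3S,4R,5R)-3,5-dimethylhept-1-ene-3,4-diol | CC[C@@H](C)[C@@H](O)[C@@](C)(O)C=C | intermediate
23 | (1E,3S,4R,5R)-3,5-dimethyl-1-(4,4,5,5-tetramethyl-1,3,2-dioxaborolan-2-yl)hept-1-ene-3,4-diol | CC[C@@H](C)[C@@H](O)[C@@](C)(O)/C=C/B1OC(C)(C)C(C)(C)O1 | intermediate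
24 | (1E,3S,4R,5R)-1-iodo-3,5-dimethylhept-1-ene-3,4-diol | CC[C@@H](C)[C@@H](O)[C@@](C)(O)/C=C/I | intermediate
25 | (7S,8S,8aS)-3-[(1E,3S,4R,5R)-3,4-dihydroxy-3,5-dimethylhept-1-en-1-yl]-7,8-dihydroxy-7-methyl-1,7,8,8a-tetrahydro-6H-isochromen-6-one (CNP0291643.4) | CC[C@@H](C)[C@@H](O)[C@@](C)(O)/C=C/C1=CC2=CC(=O)[C@@](C)(O)[C@@H](O)[C@@H]2CO1 | target

**Step count**
Total steps: 14. Longest linear sequence: 8 steps (steps 1–7, then step 14); the side-chain branch is steps 8–13, then step 14.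

**Three steps most likely to fail**

Step 14 (the proposed Heck-type C3–H alkenylation). It could fail through attack at C4 or C5, through protonation of the palladium dienolate to the 3,4-dihydro compound, or through decomposition of the unprotected dienone. The fallback uses known chemistry only; it sets out from 12 and comes back to the route at 25. K2CO3 in MeOH at 0 °C removes only the alkynyl silyl group and gives the terminal ethynyl enone F1. Sonogashira coupling of F1 with 24 (PdCl2(PPh3)2, CuI, i-Pr2NH, THF, rt) forms the same C3–C1′ bond and gives the silylated dienynone F2. Bu4NF in THF frees the pentaol dienynone F3, whose primary alkoxide closes the pyran ring by 6-endo-dig oxa-Michael addition (K2CO3/MeOH, or catalytic AuCl(PPh3)/AgOTf if base is too slow) to give 25.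

Step 6 (conjugate alkynylation and second Saegusa–Ito oxidation on a hindered, heavily silylated enone). It could fail through 1,2-addition, silyl scrambling or sluggish oxidation of the bulky silyl enol ether. The fallback installs the alkyne by 1,2-addition and oxidative transposition; it sets out from 8 and comes back at 12. Weitz–Scheffer epoxidation (H2O2, NaOH, MeOH, 0 °C) gives the epoxy ketone F4. Wharton transposition (N2H4·H2O, AcOH, MeOH) gives the allylic alcohol F5. Oxidation with MnO2 in CH2Cl2 gives the transposed enone F6. Addition of LiC≡CSiMe3 (from 9 and n-BuLi, with CeCl3, THF, −78 °C) gives the tertiary propargylic alcohol F7. Oxidative 1,3-transposition with pyridinium chlorochromate [C5H5NH][CrO3Cl] (Dauben–Michno) gives 12.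

Step 12 (cross-metathesis of a hindered tertiary allylic diol with the vinylboronate). It could stall at the quaternary allylic centre or give homodimers. The fallback builds the iodoalkene from an aldehyde instead; it sets out from 22 and comes back at 24, bypassing 23. Acetonide formation (2,2-dimethoxypropane, pyridinium p-toluenesulfonate, CH2Cl2) gives the vinyl dioxolane F8. Ozonolysis (O3, CH2Cl2/MeOH, −78 °C; then PPh3) gives the aldehyde F9. Takai olefination (CrCl2, CHI3, THF, 0 °C) gives the (E)-iodoalkenyl dioxolane F10. Acetonide hydrolysis (AcOH/H2O 4:1, 40 °C) gives 24.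

**Further compounds**
F1 | step 14 | (4S,5S,6S)-4-(((tert-butyldimethylsilyl)oxy)methyl)-3-ethynyl-6-methyl-5,6-bis((triethylsilyl)oxy)cyclohex-2-en-1-one | C1(C#C)=CC(=O)[C@@](C)(O[Si](CC)(CC)CC)[C@@H](O[Si](CC)(CC)CC)[C@@H]1CO[Si](C)(C)C(C)(C)C
F2 | step 14 | (4S,5S,6S)-4-(((tert-butyldimethylsilyl)oxy)methyl)-3-[(3E,5S,6R,7R)-5,6-dihydroxy-5,7-dimethylnon-3-en-1-yn-1-yl]-6-methyl-5,6-bis((triethylsilyl)oxy)cyclohex-2-en-1-one | CC[C@@H](C)[C@@H](O)[C@@](C)(O)/C=C/C#CC1=CC(=O)[C@@](C)(O[Si](CC)(CC)CC)[C@@H](O[Si](CC)(CC)CC)[C@@H]1CO[Si](C)(C)C(C)(C)C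
F3 | step 14 | (4S,5S,6S)-3-[(3E,5S,6R,7R)-5,6-dihydroxy-5,7-dimethylnon-3-en-1-yn-1-yl]-5,6-dihydroxy-4-(hydroxymethyl)-6-methylcyclohex-2-en-1-one | CC[C@@H](C)[C@@H](O)[C@@](C)(O)/C=C/C#CC1=CC(=O)[C@@](C)(O)[C@@H](O)[C@@H]1CO
F4 | step 6 | 4a,5-epoxide of 8 (7-oxabicyclo[4.1.0]heptan-2-one; C7, C8 and C8a as in 8) | O1C2C1C(=O)[C@@](C)(O[Si](CC)(CC)CC)[C@@H](O[Si](CC)(CC)CC)[C@@H]2CO[Si](C)(C)C(C)(C)C
F5 | step 6 | allylic alcohol from Wharton transposition of F4 (hydroxyl at C4a, C5=C6 alkene; C7, C8 and C8a as in 8) | OC1C=C[C@@](C)(O[Si](CC)(CC)CC)[C@@H](O[Si](CC)(CC)CC)[C@@H]1CO[Si](C)(C)C(C)(C)C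
F6 | step 6 | transposed enone (ketone at C4a, C5=C6 alkene; C7, C8 and C8a as in 8) | O=C1C=C[C@@](C)(O[Si](CC)(CC)CC)[C@@H](O[Si](CC)(CC)CC)[C@@H]1CO[Si](C)(C)C(C)(C)C
F7 | step 6 | tertiary propargylic alcohol from F6 (hydroxyl and (trimethylsilyl)ethynyl at C4a, C5=C6 alkene) | OC1(C#C[Si](C)(C)C)C=C[C@@](C)(O[Si](CC)(CC)CC)[C@@H](O[Si](CC)(CC)CC)[C@@H]1CO[Si](C)(C)C(C)(C)C
F8 | step 12 | (4S,5R)-5-[(2R)-butan-2-yl]-4-ethenyl-2,2,4-trimethyl-1,3-dioxolane | CC[C@@H](C)[C@H]1OC(C)(C)O[C@@]1(C)C=C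
F9 | step 12 | (4R,5R)-5-[(2R)-butan-2-yl]-2,2,4-trimethyl-1,3-dioxolane-4-carbaldehyde | CC[C@@H](C)[C@H]1OC(C)(C)O[C@@]1(C)C=O
F10 | step 12 | (4S,5R)-5-[(2R)-butan-2-yl]-4-[(E)-2-iodoethenyl]-2,2,4-trimethyl-1,3-dioxolane | CC[C@@H](C)[C@H]1OC(C)(C)O[C@@]1(C)/C=C/I
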